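All runs stem from a simulated flask with constants of no real substance; scatter was added.

The winter and dusk runs cannot be carried straight across to red, blue, green and ochre, since those flasks hold 0.110 M of partner, less than either earlier run, and stand at other temperatures.

| flask | substrate | partner | temperature | remark | time |
|---|---|---|---|---|---|
| winter | 0.10 M | 0.15 M | 24 °C | run made earlier |  |
| dusk | 0.10 M | 0.24 M | 65 °C | run made earlier |  |
| red | 0.10 M | 0.110 M | 55 °C |  | 1.5 h |
| blue | 0.10 M | 0.110 M | 5 °C |  | 1.5 h |
| green | 0.10 M | 0.110 M | 80 °C |  | 1.5 h |
| ochre | 0.10 M | 0.110 M | 30 °C |  | 1.5 h |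

winter run (percent of the substrate charged)

| time / h | target / % | substrate / % |
|---|---|---|
| 1.00 | 44.5 | 39.3 |
| 2.00 | 40.9 | 32.3 |
| 3.00 | 37.3 | 27.3 |
| 4.00 | 34.4 | 23.2 |
| 5.00 | 32.8 | 20.8 |
| 6.00 | 30.2 | 18.3 |
| 8.00 | 27.6 | 14.5 |

dusk run (percent of the substrate charged)

| time / min | target / % | substrate / % |
|---|---|---|
| 3.00 | 28.8 | 44.5 |
| 10.0 | 17.1 | 27.8 |
| 15.0 | 13.0 | 23.4 |
| 25.0 | 8.2 | 16.5 |
| 30.0 | 7.1 | 15.0 |
| 50.0 | 4.6 | 10.8 |
| 60.0 | 3.1 | 9.1 |

(standard deviation of a reading: 0.3 percentage points)

- percent here means substrate units held: one self-condensation product or side product B counts as two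
- candidate steps: substrate + partner -> target; 2 partner -> side product A; partner -> decomposed reagent; 2 substrate -> self-condensation product; substrate + target -> side product B

- the flask with the highest amount of target, in percent of the substrate charged ("all alike" if they lie within 1.5 percentage points) (red / blue / green / ochre / all alike)
- final target, as a percentage of the substrate charged, in red
- final target, as a percentage of the substrate charged, in blue
- final target, as a percentage of the substrate charged, in green
- final target, as a percentage of the substrate charged, in ochre

Two chemists dispute this. Both see a burst in each run, then target and substrate falling together, and both read that fall as substrate + target → side product B, with rate constant k. The one who made the forecast says of the flask at 5 °C: “Blue is simply slow and unfinished”. The forecast names ochre at 23%, with blue at 21%, red at 1% and green at 0%.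

Her colleague holds that survival of target matters more. At substrate concentration S, target suffers a pseudo-first-order loss with half-life ln(2)/(kS). Winter's fall from 44.5% to 34.4% over the mean substrate gives k = 2.75 M⁻¹ h⁻¹. Dusk's fall from 28.8% to 13.0% gives 117 M⁻¹ h⁻¹. These are readings, with their scatter, and together they give an activation energy of 76.5 kJ mol⁻¹, so his estimate of k at 5 °C is 0.331 M⁻¹ h⁻¹.

For blue, his first round uses the charged substrate, and target then keeps 95.2% over 1.5 h. He assumes, unproved, that blue couples as much as winter's first target reading, which gives 42.3%. Putting that back, substrate is about 57.7% of its charge, and the half-life of target under substrate attack becomes 36.3 h. His second round for blue then gives an estimate of 43.2%. For ochre, his first round with the charged substrate gives a half-life of 1.37 h, shorter than the run. He names blue.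

The simulation gives blue: blue 49.2%, ochre 29.9%, red 3.37%, green 0%.

    substrate + partner → target (k = 0.00920 M⁻¹ s⁻¹, Ea = 47.0 kJ mol⁻¹)
    2 partner → side product A (k = 0.00920 M⁻¹ s⁻¹, Ea = 58.0 kJ mol⁻¹)
    partner → decomposed reagent (k = 1.20 × 10⁻⁵ s⁻¹, Ea = 92.0 kJ mol⁻¹)
    2 substrate → self-condensation product (k = 5.50 × 10⁻⁵ M⁻¹ s⁻¹, Ea = 56.0 kJ mol⁻¹)
    substrate + target → side product B (k = 9.20 × 10⁻⁵ M⁻¹ s⁻¹, Ea = 78.0 kJ mol⁻¹)
    (constants at 5 °C)

Blue ended with 46.7% of its substrate, so the same reckoning gives a half-life of 44.8 h, longer than the run, and side product B stood at 2.21%. The forecast's word "unfinished" fits a repeat of blue at −10 °C, with the same amounts and time. There the estimate of k is 0.0503 M⁻¹ h⁻¹, and the end substrate gives a half-life of 256 h, longer still. That colder flask gave target 45.3%, less than blue, with 54% of its substrate and 14% of its partner left.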